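**Plan**
- Retrosynthesis first cuts the aryl O–S bond (phenol plus a sulfur trioxide donor); the phenol is carried as a benzyl ether.
- The imidazole is then cut at C4–C5 and N1–C2. N3, C2 and C4 with its 4-methoxybenzyl arm come from an α-substituted tosylmethyl isocyanide; C5 with its 4-(benzyloxy)benzyl arm and N1 come from an arylacetaldehyde and ammonia.
- Enabling feature: the imidazole ring has an unsubstituted C2–H between N1 and N3, a free N–H, and two different benzyl groups on C4 and C5. This is the substitution pattern an isocyanide [3+2] union with an NH aldimine leaves.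
- Forward: two one-step branches (C-benzylation of the isocyanide reagent; oxidation of the phenethyl alcohol), then the three-component union that closes the only new ring, then debenzylation and sulfation.
- Stereochemistry: the target has no stereocentre. The racemic centre of the isocyanide and the centres of the imidazoline intermediate disappear on aromatisation.

Key step: step 3

Remark: the target is achiral, so the route needs no stereocontrol. The sulfate is drawn as the free acid and is expected to be isolated as the imidazolium sulfate inner salt.

**Route**

Step 1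
Reactants: 1 tosylmethyl isocyanide (TosMIC); 2 4-methoxybenzyl chloride
Product: 3 1-{[1-isocyano-2-(4-methoxyphenyl)ethyl]sulfonyl}-4-methylbenzene (α-(4-methoxybenzyl)TosMIC, racemic)
Conditions: 1 (1.2 equiv), 2 (1.0 equiv), n-Bu4NI (0.2 equiv), 30% aq NaOH, CH2Cl2, 0 °C
Reagents that add atoms: none
Why: Phase-transfer C-alkylation of the methylene flanked by sulfonyl and isocyano groups with a benzylic halide is the standard entry to α-monosubstituted TosMIC reagents, and the slight excess of 1, the low temperature and the iodide co-catalyst should hold it at monoalkylation; the new centre is racemic and is erased in step 3.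

Step 2
Reactants: 4 2-[4-(benzyloxy)phenyl]ethanol
Product: 5 2-[4-(benzyloxy)phenyl]acetaldehyde
Conditions: Dess–Martin periodinane (1.2 equiv), CH2Cl2, 0 °C → rt; used crude the same day
Reagents that add atoms: none
Why: Dess–Martin oxidation of a primary alcohol stops at the aldehyde under neutral, non-aqueous conditions that leave the benzyl ether untouched, and immediate use limits self-aldol condensation of the enolisable arylacetaldehyde.

Step 3
Reactants: 3 α-(4-methoxybenzyl)TosMIC; 5 2-[4-(benzyloxy)phenyl]acetaldehyde; 6 ammonia
Product: 9 4-[4-(benzyloxy)benzyl]-5-(4-methoxybenzyl)-1H-imidazole, via NH aldimine 7 (not isolated), via 4-tosyl-2-imidazoline 8 (not isolated)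
Conditions: 5 (1.5 equiv), NH3 (7 M in MeOH, 15 equiv), THF, 0 °C, 1 h; then 3 (1.0 equiv), K2CO3 (2 equiv), 0 °C → rt
Reagents that add atoms: none
Why: Ammonia condenses with 5 to the NH aldimine 7, carbonate deprotonates 3 at the carbon between the sulfonyl and isocyano groups, and this carbanion adds to the imine carbon to form C4–C5. The resulting nitrogen anion attacks the isocyanide carbon in a 5-endo-dig closure (N1–C2) to give imidazoline 8, which loses p-toluenesulfinic acid and aromatises, so C2 remains C–H without any oxidant. The closest known reaction type is the van Leusen three-component imidazole synthesis with ammonia as the amine component, a formal [3+2] of a sulfonylmethyl isocyanide across C=N. No stereocentre is set: racemic 3 and all diastereomers of 8 converge on one aromatic ring, and the two N–H tautomers of 9 are the same compound, so there is no regiochemical question. The selectivity needed is attack on the imine instead of the free aldehyde (which would give the oxazole) and instead of enolisation; it is secured by converting 5 fully to 7 with a large excess of ammonia at 0 °C before 3 and base are added. The benzyl and methyl ethers are inert to ammonia and carbonate.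

Step 4
Reactants: 9 4-[4-(benzyloxy)benzyl]-5-(4-methoxybenzyl)-1H-imidazole
Product: 10 4-{[5-(4-methoxybenzyl)-1H-imidazol-4-yl]methyl}phenol
Conditions: H2 (1 atm), 10% Pd/C, MeOH–AcOH (10:1), rt
Reagents that add atoms: none
Why: Catalytic hydrogenolysis cleaves the aryl benzyl ether while the C-benzyl links to the imidazole, the aryl methyl ether and the heteroaromatic ring are stable at 1 atm and room temperature, and acetic acid keeps the basic imidazole protonated so it does not block the palladium surface.

Step 5
Reactants: 10 4-{[5-(4-methoxybenzyl)-1H-imidazol-4-yl]methyl}phenol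
Product: 11 Melanocin F, 4-{[5-(4-methoxybenzyl)-1H-imidazol-4-yl]methyl}phenyl hydrogen sulfate
Conditions: SO3·pyridine (2 equiv), pyridine, 0 °C → rt; then H2O, pH 7 (aq NaHCO3); C18 chromatography (H2O/MeOH)
Reagents that add atoms: sulfur trioxide–pyridine complex, O=S(=O)([O-])[n+]1ccccc1
Why: O-Sulfation of a phenol with a sulfur trioxide–amine complex is the standard route to aryl hydrogen sulfates; the complex is too mild to sulfonate the anisole ring, any sulfonation at imidazole nitrogen should revert on aqueous work-up because N-sulfoimidazoles are themselves SO3 donors, and the neutral work-up avoids acid hydrolysis of the aryl sulfate.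

**Compound list**
1 | tosylmethyl isocyanide (TosMIC) | Cc1ccc(S(=O)(=O)C[N+]#[C-])cc1 | starting material
2 | 4-methoxybenzyl chloride | COc1ccc(CCl)cc1 | starting material
3 | 1-{[1-isocyano-2-(4-methoxyphenyl)ethyl]sulfonyl}-4-methylbenzene (racemic) | COc1ccc(CC([N+]#[C-])S(=O)(=O)c2ccc(C)cc2)cc1 | intermediate
4 | 2-[4-(benzyloxy)phenyl]ethanol | OCCc1ccc(OCc2ccccc2)cc1 | starting material
5 | 2-[4-(benzyloxy)phenyl]acetaldehyde | O=CCc1ccc(OCc2ccccc2)cc1 | intermediate
6 | ammonia | N | starting material
7 | 2-[4-(benzyloxy)phenyl]ethan-1-imine (NH aldimine, not isolated) | N=CCc1ccc(OCc2ccccc2)cc1 | intermediate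
8 | 5-[4-(benzyloxy)benzyl]-4-(4-methoxybenzyl)-4-tosyl-4,5-dihydro-1H-imidazole (racemic diastereomer mixture, not isolated) | COc1ccc(CC2(S(=O)(=O)c3ccc(C)cc3)N=CNC2Cc2ccc(OCc3ccccc3)cc2)cc1 | intermediate
9 | 4-[4-(benzyloxy)benzyl]-5-(4-methoxybenzyl)-1H-imidazole | COc1ccc(Cc2[nH]cnc2Cc2ccc(OCc3ccccc3)cc2)cc1 | intermediate
10 | 4-{[5-(4-methoxybenzyl)-1H-imidazol-4-yl]methyl}phenol | COc1ccc(Cc2[nH]cnc2Cc2ccc(O)cc2)cc1 | intermediate
11 | Melanocin F, 4-{[5-(4-methoxybenzyl)-1H-imidazol-4-yl]methyl}phenyl hydrogen sulfate | COc1ccc(Cc2[nH]cnc2Cc2ccc(OS(=O)(=O)O)cc2)cc1 | target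

**Count**
Total steps: 5. Longest linear sequence: 4 (step 1 or step 2, then steps 3, 4, 5).

**Steps most likely to fail**

Step 3. The aldehyde may not be fully converted to the imine, so the isocyanide anion is consumed by the carbonyl group; the imine may also tautomerise to the enamine and self-condense. The fallback accepts the carbonyl pathway and changes the heteroatom afterwards. It sets out from 3 and 5: K2CO3 in MeOH at reflux (van Leusen oxazole synthesis) should give 5-[4-(benzyloxy)benzyl]-4-(4-methoxybenzyl)-1,3-oxazole F1. Heating this oxazole in formamide saturated with ammonia in a sealed vessel at about 180 °C (oxazole-to-imidazole ring transformation: ring opening at C2 and reclosure with loss of water) comes back to the route at 9.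

Step 5. Sulfur trioxide may be taken up by the imidazole nitrogen in competition with the phenol, and the inner salt may be lost or hydrolysed during isolation. The fallback masks the imidazole first and sets out from 10. Boc2O (1.0 equiv, no acylation catalyst) in MeCN at rt should acylate only the imidazole N–H to give tert-butyl 4-(4-hydroxybenzyl)-5-(4-methoxybenzyl)-1H-imidazole-1-carboxylate F2 (drawn as one N-regioisomer; the other converges). SO3·pyridine in pyridine then gives tert-butyl 5-(4-methoxybenzyl)-4-[4-(sulfooxy)benzyl]-1H-imidazole-1-carboxylate F3, handled as its pyridinium or sodium salt and purifiable as an ordinary anionic sulfate. Catalytic K2CO3 in MeOH at rt removes the N-Boc group under basic conditions that aryl sulfates tolerate, and the route is rejoined at 11.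

Step 2. The arylacetaldehyde may self-condense or air-oxidise during work-up and storage, so that less monomeric aldehyde than intended reaches step 3. The fallback isolates a stable crystalline surrogate and sets out from 4. Oxidation with catalytic TEMPO and PhI(OAc)2 in CH2Cl2 at rt, followed by shaking the organic phase with saturated aqueous NaHSO3 and ethanol, should precipitate sodium 2-[4-(benzyloxy)phenyl]-1-hydroxyethane-1-sulfonate F4 (racemic). This adduct can be filtered, washed and stored. Aqueous Na2CO3/EtOAc releases the aldehyde immediately before use, returning to the route at 5.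

**Further compounds**
F1 | step 3 | 5-[4-(benzyloxy)benzyl]-4-(4-methoxybenzyl)-1,3-oxazole | COc1ccc(Cc2ncoc2Cc2ccc(OCc3ccccc3)cc2)cc1
F2 | step 5 | tert-butyl 4-(4-hydroxybenzyl)-5-(4-methoxybenzyl)-1H-imidazole-1-carboxylate | COc1ccc(Cc2c(Cc3ccc(O)cc3)ncn2C(=O)OC(C)(C)C)cc1
F3 | step 5 | tert-butyl 5-(4-methoxybenzyl)-4-[4-(sulfooxy)benzyl]-1H-imidazole-1-carboxylate | COc1ccc(Cc2c(Cc3ccc(OS(=O)(=O)O)cc3)ncn2C(=O)OC(C)(C)C)cc1
F4 | step 2 | sodium 2-[4-(benzyloxy)phenyl]-1-hydroxyethane-1-sulfonate (racemic) | [Na+].[O-]S(=O)(=O)C(O)Cc1ccc(OCc2ccccc2)cc1
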